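**Remark on the chemistry:** the target, (2,4-dimethoxyphenyl)(6,7-dimethoxy-1H-isochromen-3-yl)methanone, has no stereocentre and no stereogenic double bond (C3=C4 is endocyclic). It is achiral, so the route needs no stereocontrol.

## Retrosynthetic overview

1. The pyran ring of target 8 is cut at O2–C3 and at C4–C4a. This gives veratryl alcohol 5 (arene, C1H2 and O2) and a two-carbon unit C3–C4 that carries the aroyl group.
2. Enabling feature: C3 sits between the aroyl C=O and C4. With C4 at the aldehyde level, C3 is the central carbon of a 1,3-dicarbonyl and can be a diazo (carbene) carbon that inserts into the O2–H bond.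
3. C4a lies para to the C7 methoxy group, the most nucleophilic carbon of the veratryl ring. The formyl carbon C4 therefore closes the ring by Friedel–Crafts attack, and loss of water gives C3=C4.
4. Diazo ketoaldehyde 4 comes from diazoketone 2 by Vilsmeier C-formylation, and 2 from acid chloride 1.
5. Ring order: both benzene rings are bought; the pyran ring is the only ring formed, in the last step.

Key step: step 3

## Route

Step 1
Reactants: 1 2,4-dimethoxybenzoyl chloride
Product: 2 2-diazo-1-(2,4-dimethoxyphenyl)ethan-1-one
Conditions: TMSCHN2 (2 equiv, 2 M in hexanes), THF–MeCN 1:1, 0 °C → rt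
Reagents that add atoms: (trimethylsilyl)diazomethane, C[Si](C)(C)C=[N+]=[N-]
Why: Acylation of a diazoalkane by an acid chloride (Arndt–Eistert-type diazoketone synthesis, trimethylsilyldiazomethane variant), in which the C-silyl group is lost as the chlorosilane.

Step 2
Reactants: 2 2-diazo-1-(2,4-dimethoxyphenyl)ethan-1-one
Product: 4 2-diazo-3-(2,4-dimethoxyphenyl)-3-oxopropanal, via N-[2-diazo-3-(2,4-dimethoxyphenyl)-3-oxopropylidene]-N-methylmethanaminium chloride 3 (not isolated)
Conditions: [Me2N=CHCl]Cl (1.2 equiv), 2,6-lutidine (1.2 equiv), CHCl3, 0 °C → rt; then 10% aq. AcOH, rt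
Reagents that add atoms: (chloromethylene)dimethyliminium chloride, C[N+](C)=CCl.[Cl-]; water, O
Why: Vilsmeier C-formylation of the nucleophilic diazo carbon of an α-diazoketone, with 2,6-lutidine taking up the HCl that would otherwise destroy 2, followed by hydrolysis of iminium salt 3 to the aldehyde.

Step 3
Reactants: 4 2-diazo-3-(2,4-dimethoxyphenyl)-3-oxopropanal; 5 (3,4-dimethoxyphenyl)methanol (veratryl alcohol)
Product: 8 (2,4-dimethoxyphenyl)(6,7-dimethoxy-1H-isochromen-3-yl)methanone (target), via 2-[(3,4-dimethoxyphenyl)methoxy]-3-(2,4-dimethoxyphenyl)-3-oxopropanal 6 (not isolated), via (2,4-dimethoxyphenyl)(4-hydroxy-6,7-dimethoxy-3,4-dihydro-1H-isochromen-3-yl)methanone 7 (not isolated)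
Conditions: Rh2(OAc)4 (1 mol %), DCE, 60 °C, slow addition of 4 (1.1 equiv) to 5 (1.0 equiv); then Sc(OTf)3 (10 mol %), 4 Å MS, 60 °C, same flask
Reagents that add atoms: none
Why: Proposed new method: Rh2(OAc)4 turns 4 into an acceptor/acceptor rhodium carbenoid that the primary hydroxyl of 5 traps as an oxonium ylide, and proton transfer completes the O–H insertion (bond O2–C3) to give 6, which rests as its enol; Sc(OTf)3 then binds the 1,3-dicarbonyl unit of 6, the veratryl ring carbon para to a methoxy group attacks the formyl carbon (bond C4–C4a) to give carbinol 7, and the benzylic hydroxyl is lost by dehydration into conjugation with the aroyl group. The closest known reaction types are the Rh(II)-catalysed O–H insertion of 2-diazo-1,3-dicarbonyl compounds into alcohols, the Pomeranz–Fritsch and Bradsher cyclodehydrations of aryl-tethered aldehydes, and the Lewis-acid-catalysed Friedel–Crafts alkenylation of electron-rich arenes with 1,3-dicarbonyl compounds; joining them in one flask to build a 1H-isochromene is the new part. The pyran ring, the only ring formed, closes in a 6-exo-trig Friedel–Crafts hydroxyalkylation that follows the intermolecular insertion. No stereocentre remains, because the two carbinol stereocentres of 7 (C3 and C4, formed without control) are erased by the dehydration. The step needs O–H insertion to win over ylide formation at the ortho-methoxy group and over attack on the arenes (secured by the unhindered primary alcohol and slow addition of 4), the formyl and not the aroyl carbon as electrophile (the aroyl carbonyl is deactivated by its 2,4-dimethoxyphenyl ring and more hindered), and closure para and not ortho to a methoxy group (favoured electronically and sterically, as in Pictet–Spengler closures of 3,4-dimethoxyphenyl systems).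

## Compound list

1 | 2,4-dimethoxybenzoyl chloride | COc1ccc(C(=O)Cl)c(OC)c1 | starting material
2 | 2-diazo-1-(2,4-dimethoxyphenyl)ethan-1-one | COc1ccc(C(=O)C=[N+]=[N-])c(OC)c1 | intermediate
3 | N-[2-diazo-3-(2,4-dimethoxyphenyl)-3-oxopropylidene]-N-methylmethanaminium chloride (not isolated) | COc1ccc(C(=O)C(=[N+]=[N-])C=[N+](C)C)c(OC)c1.[Cl-] | intermediate
4 | 2-diazo-3-(2,4-dimethoxyphenyl)-3-oxopropanal | COc1ccc(C(=O)C(=[N+]=[N-])C=O)c(OC)c1 | intermediate
5 | (3,4-dimethoxyphenyl)methanol (veratryl alcohol) | COc1ccc(CO)cc1OC | starting material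
6 | 2-[(3,4-dimethoxyphenyl)methoxy]-3-(2,4-dimethoxyphenyl)-3-oxopropanal (drawn as the keto aldehyde, expected to rest as its enol; not isolated) | COc1ccc(C(=O)C(OCc2ccc(OC)c(OC)c2)C=O)c(OC)c1 | intermediate
7 | (2,4-dimethoxyphenyl)(4-hydroxy-6,7-dimethoxy-3,4-dihydro-1H-isochromen-3-yl)methanone (mixture of diastereomers, not isolated) | COc1ccc(C(=O)C2OCc3cc(OC)c(OC)cc3C2O)c(OC)c1 | intermediate
8 | (2,4-dimethoxyphenyl)(6,7-dimethoxy-1H-isochromen-3-yl)methanone | COc1ccc(C(=O)C2=Cc3cc(OC)c(OC)cc3CO2)c(OC)c1 | target

## Summary

Total step count: 3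
Longest linear sequence: 3 steps (1 → 2 → 4 → 8); veratryl alcohol 5 enters in step 3.

## Steps most likely to fail

**Step 3 (proposed new method).** Three processes may defeat it:
- the carbenoid may be captured within the molecule by the ortho-methoxy oxygen before the alcohol arrives;
- the Lewis acid may ionise the benzylic C–O bond of the veratryl ether, leading to oligomerisation of the veratryl unit before ring closure;
- the enolised formyl group may be too weak an electrophile for the Friedel–Crafts closure.

The fallback uses known chemistry and closes the ring by forming C3=C4 instead. It sets out from 5 and 2 and comes back to the route at 8. Veratryl alcohol 5 would be brominated para to the 3-methoxy group (NBS, MeCN, 0 °C) to give (2-bromo-4,5-dimethoxyphenyl)methanol F1. Rh2(OAc)4-catalysed O–H insertion of diazoketone 2 into F1 (CH2Cl2, rt) should give 2-[(2-bromo-4,5-dimethoxyphenyl)methoxy]-1-(2,4-dimethoxyphenyl)ethan-1-one F2. Palladium-catalysed reductive carbonylation of the aryl bromide (Pd(OAc)2, di(1-adamantyl)-n-butylphosphine, CO/H2, TMEDA, toluene, 100 °C) should give 2-{[2-(2,4-dimethoxyphenyl)-2-oxoethoxy]methyl}-4,5-dimethoxybenzaldehyde F3. Intramolecular aldol condensation of F3 (piperidine, AcOH, toluene, reflux) should then close the pyran ring and give 8.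

**Step 2.** Loss of dinitrogen from 2 by protonation (chloromethyl ketone formation) may compete with C-formylation, and the electron-rich arene may be formylated as a side process.

The fallback avoids the diazo aldehyde. It sets out from 2 and 5 and comes back to the route at 6. Rh2(OAc)4-catalysed O–H insertion of 2 into 5 (CH2Cl2, rt) should give 2-[(3,4-dimethoxyphenyl)methoxy]-1-(2,4-dimethoxyphenyl)ethan-1-one F4. Claisen formylation of F4 (HCO2Et, NaH, THF, 0 °C → rt, then mild acidification) should give 6. Compound 6 would then be cyclised with Sc(OTf)3 as in the second stage of step 3.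

**Step 1.** Acylation of the diazoalkane by the electron-rich, ortho-substituted acid chloride may be slow, and the acid released may convert the product into the chloromethyl ketone.

The fallback builds the diazo group by diazo transfer instead. It sets out from 1 and comes back to the route at 2. Iron-catalysed coupling of 1 with MeMgBr (Fe(acac)3, THF, −78 °C) should give 1-(2,4-dimethoxyphenyl)ethan-1-one F5, which can also be bought. Condensation with DMF dimethyl acetal (110 °C) should give (E)-3-(dimethylamino)-1-(2,4-dimethoxyphenyl)prop-2-en-1-one F6. Diazo transfer from tosyl azide to this enaminone (TsN3, CH2Cl2, rt), with loss of the sulfonyl formamidine, should give 2.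

## Further compounds

F1 | step 3 | (2-bromo-4,5-dimethoxyphenyl)methanol | COc1cc(Br)c(CO)cc1OC
F2 | step 3 | 2-[(2-bromo-4,5-dimethoxyphenyl)methoxy]-1-(2,4-dimethoxyphenyl)ethan-1-one | COc1ccc(C(=O)COCc2cc(OC)c(OC)cc2Br)c(OC)c1
F3 | step 3 | 2-{[2-(2,4-dimethoxyphenyl)-2-oxoethoxy]methyl}-4,5-dimethoxybenzaldehyde | COc1ccc(C(=O)COCc2cc(OC)c(OC)cc2C=O)c(OC)c1
F4 | step 2 | 2-[(3,4-dimethoxyphenyl)methoxy]-1-(2,4-dimethoxyphenyl)ethan-1-one | COc1ccc(C(=O)COCc2ccc(OC)c(OC)c2)c(OC)c1
F5 | step 1 | 1-(2,4-dimethoxyphenyl)ethan-1-one | CC(=O)c1ccc(OC)cc1OC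
F6 | step 1 | (E)-3-(dimethylamino)-1-(2,4-dimethoxyphenyl)prop-2-en-1-one | COc1ccc(C(=O)/C=C/N(C)C)c(OC)c1
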